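All runs are simulated with made-up constants; scatter was added.

The chemist at this bench doses Q onto the catalyst E and wants G, while Q also turns into L without E.

| flask | Q | E | temperature | remark | time |
|---|---|---|---|---|---|
| alpha | 0.79 M (fed, over 6.0 min) | 0.51 mM | 60 °C | run made earlier; the fed solution adds 0.25 times the starting volume |  |
| epsilon | 0.79 M (fed, over 6.0 min) | 3.9 mM | 88 °C | run made earlier; the fed solution adds 0.25 times the starting volume |  |
| theta | 1.7 M (fed, over 6.0 min) | 1.6 mM | 60 °C | run made earlier; the fed solution adds 0.25 times the starting volume |  |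
| south-east | 2.5 M (fed, over 25 min) | 0.80 mM | 80 °C | the fed solution adds 0.25 times the starting volume | 8.0 min |
| south | 0.79 M (fed, over 2.0 min) | 0.40 mM | 65 °C | the fed solution adds 0.25 times the starting volume | 8.0 min |
| north | 0.79 M (fed, over 6.0 min) | 1.6 mM | 80 °C | the fed solution adds 0.25 times the starting volume | 8.0 min |
| north-west | 0.79 M (fed, over 12 min) | 1.6 mM | 110 °C | the fed solution adds 0.25 times the starting volume | 8.0 min |
| east | 0.79 M (fed, over 20 min) | 2.5 mM | 80 °C | the fed solution adds 0.25 times the starting volume | 8.0 min |

- alpha (time / min: G / %, L / %): 1.33: 0, 0; 4.00: 2.8, 2.3; 8.00: 8.2, 10.1; 10.0: 10.9, 13.4; 15.0: 16.8, 19.4; 20.0: 23.3, 27.3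
- epsilon (time / min: G / %, L / %): 1.33: 6.1, 4.2; 2.50: 17.6, 10.1; 4.00: 32.3, 17.4; 5.00: 40.6, 23.1; 6.00: 49.1, 31.1; 8.00: 57.0, 35.8
- theta (time / min: G / %, L / %): 4.00: 7.5, 3.5; 8.00: 21.8, 8.7; 15.0: 39.2, 17.6; 20.0: 49.5, 19.8

(scatter of a reading: 1 percentage point)

- a species is counted by the Q in it: one D or X counts as two
- amounts and yields of G count X too
- charges are per starting volume, the dose included; the dosed solution carries all of it
- candidate steps: Q + E -> E + G; Q -> L; 2 Q -> D; Q + G <-> X
- percentages count the whole charge, also what has not yet gone in
- in an amount of G, one X counts as one G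

1. the flasks by share of G in all that became G or L, highest first, at 8.0 min (south-east / south / north / north-west / east)
2. the share of G in all that became G or L of the flask you put first, at 8.0 min
3. the share of G in all that became G or L of the flask you put last, at 8.0 min

At first sight the runs disagree. Epsilon holds 7.65 times the E of alpha, yet its last ratio of G to L is 1.59 against 0.853.

I divide each ratio by the starting E and call this the selectivity factor: G formed per L formed per mM of E. If the listed steps hold, each of the two rates carries the amount of Q once, so Q cancels from their ratio. The dosing does not cancel: with the whole dose in, the volume is 1.25 times the starting one and E is thinner by that factor, so the ratio shifts as the feed goes in. The factor on the starting E is therefore not strictly constant at one temperature, and I freeze it as an approximation.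

Alpha reads 1.67 mM⁻¹ and theta 1.56 mM⁻¹ at 60 °C, though theta holds twice the Q. Epsilon reads 0.408 mM⁻¹ at 88 °C, less than alpha. So the extra E in epsilon is real, and the higher temperature has lowered the factor.

I draw its logarithm straight between those temperatures and read 0.611 mM⁻¹ at 80 °C, the selectivity factor of the flasks at that temperature. There I take the ratio as roughly this factor times the starting E, and the share is the ratio over one plus the ratio. Hence east stands at 60.4% and north at 49.4%, and south-east lies below both, with less E.

The forecast, holding that the ratio “scales with E and hardly with Q”, gives east > north > south-east > south > north-west, with 62% (56% to 67%) first and 21% (16% to 27%) last. For east that is higher than my figure.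

The flasks give east > north > south-east > south > north-west, with 62.0% in east and 22.1% in north-west.

    Q + E → E + G (k = 2.09 L mol⁻¹ s⁻¹, Ea = 52.0 kJ mol⁻¹)
    Q → L (k = 0.00303 s⁻¹, Ea = 100 kJ mol⁻¹)
    2 Q → D (k = 1.03 × 10⁻⁶ L mol⁻¹ s⁻¹, Ea = 100 kJ mol⁻¹)
    Q + G ⇌ X, settled at all times (K = 0.490 L mol⁻¹, ΔH = −12.0 kJ mol⁻¹)
    (constants at 80 °C)

My factor of 0.611 mM⁻¹ gave 49.4% for north, which stands at 48.4%. With E cut to 0.800 mM and the rest as in north, the factor gives 32.8%, and that flask stands at 31.9%. In north-west, the turning of Q into L uses Q 3.5 times as fast as the turning into G at 4.18 min, and 3.8 times as fast at 8.00 min.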